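The central pyrrole ring is disconnected at C2–C3 and C4–C5: N1, C2 with its carboxyl carbon and C5 come from an isocyanoacetate ester, while C3 and C4 with their indol-3-yl groups come from a nitroalkene. A Barton–Zard annulation makes both bonds, closes the ring and aromatises it in one operation by expelling nitrite. It exploits two features of the pyrrole: C3 and C4 bear identical indolyl groups, so the orientation of the partners is immaterial, and C5 emerges as C–H, the one site left for the acetyl group. The precursor is a nitroethene carrying an N-tosylindol-3-yl group on each alkene carbon, reached by Henry condensation; acetylation and one basic hydrolysis complete the synthesis.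

Key step: step 3

Assumption: 3-bromo-1-tosylindole and 1-tosylindole-3-carbaldehyde are taken as catalogue compounds, and the N-tosyl group (tosyl = 4-methylbenzenesulfonyl) serves as the indole protection throughout.

Step 1
Reactants: 1 3-bromo-1-tosyl-1H-indole; 2 nitromethane
Product: 3 3-(nitromethyl)-1-tosyl-1H-indole
Conditions: Pd2(dba)3 (2.5 mol %), XPhos (6 mol %), Cs2CO3, 4 Å MS, 2 as solvent, 50 °C; aq NH4Cl work-up
Reagents that add atoms: none
Why: Palladium-catalysed α-arylation of nitromethane (cross-coupling of an aryl bromide with a nitronate): zerovalent palladium should insert into the C3–Br bond, bromide should be exchanged for the cesium nitronate and reductive elimination from the bulky biarylphosphine complex should form the C3–CH2NO2 bond, while the large excess of 2 suppresses a second arylation.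

Step 2
Reactants: 4 1-tosyl-1H-indole-3-carbaldehyde; 3 3-(nitromethyl)-1-tosyl-1H-indole
Product: 6 (E)-1-nitro-1,2-bis(1-tosylindol-3-yl)ethene, via N-butylimine 5 (not isolated)
Conditions: n-BuNH2, 4 Å MS, toluene, rt; then 3, AcOH, 50 °C
Reagents that add atoms: none
Why: Henry (nitroaldol) condensation run through the preformed N-butylimine: the aci form of 3 should add to protonated 5 and the β-amino nitro adduct should lose butylamine in acetic acid to give the conjugated nitroalkene, for which the E geometry (nitro group trans to the β-indolyl group, the two indolyl groups cis) is thermodynamically preferred, although either geometry would serve in step 3.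

Step 3
Reactants: 6 (E)-1-nitro-1,2-bis(1-tosylindol-3-yl)ethene; 7 methyl isocyanoacetate
Product: 9 methyl 3,4-bis(1-tosylindol-3-yl)-1H-pyrrole-2-carboxylate, via 2H-pyrrole 8 (not isolated)
Conditions: DBU, THF, 0 °C to rt
Reagents that add atoms: none
Why: Barton–Zard pyrrole synthesis: DBU deprotonates 7, the carbanion adds in Michael fashion to the hydrogen-bearing alkene carbon of 6 (bond C2–C3), and the carbon of the resulting nitronate attacks the isocyanide carbon (bond C4–C5), which closes the five-membered ring in the 5-endo-dig mode. Protonation of the cyclic imidoyl anion, E1cB loss of nitrite and a hydrogen shift from C2 to nitrogen in 2H-pyrrole 8 should then give the aromatic 1H-pyrrole, so that the departing nitro group supplies the oxidation level of the pyrrole and no oxidant is called for. The closest known case is the same annulation applied to 1,2-diaryl-1-nitroethenes, which furnishes 3,4-diarylpyrrole-2-carboxylic esters. No stereocentre has to be set: the sp3 centres of the cyclic adducts disappear on aromatisation, which also makes the alkene geometry of 6 irrelevant. The only selectivity at stake is the orientation of the two partners, and it cannot lead to isomers here because C3 and C4 receive the same 1-tosylindol-3-yl group from either alkene carbon, while the isocyanoacetate itself fixes the ester at C2 and hydrogen at C5. The electron-withdrawing sulfonyl groups stop the indole nitrogen lone pairs from quenching the electrophilicity of the nitroalkene, and they, like the methyl ester, should survive DBU in an aprotic solvent.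

Step 4
Reactants: 9 methyl 3,4-bis(1-tosylindol-3-yl)-1H-pyrrole-2-carboxylate
Product: 10 methyl 5-acetyl-3,4-bis(1-tosylindol-3-yl)-1H-pyrrole-2-carboxylate
Conditions: AcCl, SnCl4, CH2Cl2, 0 °C to rt
Reagents that add atoms: acetyl chloride, CC(=O)Cl
Why: Friedel–Crafts acylation: C5 is the only unsubstituted carbon of the pyrrole and an α-position, so the acylium equivalent formed from acetyl chloride and SnCl4 should attack there, whereas the N-sulfonylindoles are deactivated and have their own C3 positions occupied.

Step 5
Reactants: 10 methyl 5-acetyl-3,4-bis(1-tosylindol-3-yl)-1H-pyrrole-2-carboxylate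
Product: 11 5-acetyl-3,4-di(1H-indol-3-yl)-1H-pyrrole-2-carboxylic acid
Conditions: KOH (excess), MeOH/THF/H2O, reflux; then 1 M HCl to pH 3, 0 °C
Reagents that add atoms: potassium hydroxide, [K+].[OH-]
Why: Base hydrolysis (sulfonamide cleavage and ester saponification): hydroxide should attack sulfur of each N-sulfonylindole with the indolide as leaving group and saponify the methyl ester in the same pot, and cold acidification should then liberate the acid, which the 5-acetyl group protects against protodecarboxylation.

Compound list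
1 | 3-bromo-1-tosyl-1H-indole (tosyl = 4-methylbenzenesulfonyl on N1) | Cc1ccc(cc1)S(=O)(=O)n1cc(Br)c2ccccc12 | starting material
2 | nitromethane | C[N+](=O)[O-] | starting material
3 | 3-(nitromethyl)-1-tosyl-1H-indole | Cc1ccc(cc1)S(=O)(=O)n1cc(C[N+](=O)[O-])c2ccccc12 | intermediate
4 | 1-tosyl-1H-indole-3-carbaldehyde | Cc1ccc(cc1)S(=O)(=O)n1cc(C=O)c2ccccc12 | starting material
5 | (E)-N-butyl-1-(1-tosylindol-3-yl)methanimine (not isolated) | CCCC/N=C/c1cn(S(=O)(=O)c2ccc(C)cc2)c2ccccc12 | intermediate
6 | (E)-1-nitro-1,2-bis(1-tosylindol-3-yl)ethene (nitro group trans to the indolyl group on the other alkene carbon) | O=[N+]([O-])/C(c1cn(S(=O)(=O)c2ccc(C)cc2)c2ccccc12)=C/c1cn(S(=O)(=O)c2ccc(C)cc2)c2ccccc12 | intermediate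
7 | methyl isocyanoacetate | [C-]#[N+]CC(=O)OC | starting material
8 | methyl 3,4-bis(1-tosylindol-3-yl)-2H-pyrrole-2-carboxylate (racemic at C2; not isolated) | COC(=O)C1N=CC(c2cn(S(=O)(=O)c3ccc(C)cc3)c3ccccc23)=C1c1cn(S(=O)(=O)c2ccc(C)cc2)c2ccccc12 | intermediate
9 | methyl 3,4-bis(1-tosylindol-3-yl)-1H-pyrrole-2-carboxylate | COC(=O)c1[nH]cc(-c2cn(S(=O)(=O)c3ccc(C)cc3)c3ccccc23)c1-c1cn(S(=O)(=O)c2ccc(C)cc2)c2ccccc12 | intermediate
10 | methyl 5-acetyl-3,4-bis(1-tosylindol-3-yl)-1H-pyrrole-2-carboxylate | COC(=O)c1[nH]c(C(C)=O)c(-c2cn(S(=O)(=O)c3ccc(C)cc3)c3ccccc23)c1-c1cn(S(=O)(=O)c2ccc(C)cc2)c2ccccc12 | intermediate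
11 | 5-acetyl-3,4-di(1H-indol-3-yl)-1H-pyrrole-2-carboxylic acid (achiral) | CC(=O)c1[nH]c(C(=O)O)c(-c2c[nH]c3ccccc23)c1-c1c[nH]c2ccccc12 | target

Total step count: 5. Longest linear sequence: 5 steps (1 → 3 → 6 → 9 → 10 → 11).

Steps most likely to fail

First, step 3, the key step. Conjugate addition to the doubly arylated, sterically shielded alkene may be slow, so that base-mediated self-condensation of the isocyanoacetate or oligomerisation of the nitroalkene outruns it. The cyclic adduct may also stall before nitrite is expelled. The fallback assembles the same ester by cross-coupling on a preformed pyrrole; it sets out from bromide 1 and returns to the route at 9.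
- Miyaura borylation of 1 (bis(pinacolato)diboron, Pd(dppf)Cl2, KOAc, dioxane, 80 °C) should give 1-tosyl-3-(4,4,5,5-tetramethyl-1,3,2-dioxaborolan-2-yl)indole F1.
- Twofold Suzuki–Miyaura coupling of F1 with commercial 3,4-dibromo-1-(triisopropylsilyl)pyrrole (Pd(PPh3)4, aqueous Na2CO3, DME, 80 °C) should give 3,4-bis(1-tosylindol-3-yl)-1-(triisopropylsilyl)pyrrole F2.
- TBAF in THF at 0 °C should remove the silyl group to give 3,4-bis(1-tosylindol-3-yl)-1H-pyrrole F3.
- Trichloroacetyl chloride in CH2Cl2 should acylate one of the two equivalent α-positions to give 2,2,2-trichloro-1-[3,4-bis(1-tosylindol-3-yl)-1H-pyrrol-2-yl]ethanone F4.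
- Methanol with Et3N should cleave the trichloromethyl ketone in haloform fashion to ester 9.

Second, step 1. Catalyst turnover may stall because the nitronate binds palladium too firmly, or the product nitronate may be arylated a second time or degrade under the basic conditions. The fallback replaces the cross-coupling by a classical functional-group sequence; it sets out from aldehyde 4 and returns at 3.
- NaBH4 in MeOH/THF at 0 °C should reduce 4 to (1-tosylindol-3-yl)methanol F5.
- PBr3 in CH2Cl2 at 0 °C should convert it into 3-(bromomethyl)-1-tosylindole F6.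
- AgNO2 in Et2O at 0 °C to rt in the dark (Victor Meyer reaction) should displace bromide to give 3 after chromatography.

Third, step 4. Complexation of the Lewis acid with the ester and the pyrrole N–H may deactivate the ring, so that acylation becomes slow and site selectivity is lost to the benzo rings of the indoles. The fallback installs the acetyl group by halogenation and cross-coupling; it sets out from 9 and returns at 10.
- N-Iodosuccinimide in DMF at 0 °C should iodinate the free α-position to give methyl 5-iodo-3,4-bis(1-tosylindol-3-yl)-1H-pyrrole-2-carboxylate F7.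
- Stille coupling with tributyl(1-ethoxyvinyl)stannane (Pd(PPh3)4, toluene, 100 °C) should give methyl 5-(1-ethoxyvinyl)-3,4-bis(1-tosylindol-3-yl)-1H-pyrrole-2-carboxylate F8.
- 1 M HCl in THF at rt should hydrolyse the enol ether to ketone 10.

Further compounds
F1 | step 3 | 1-tosyl-3-(4,4,5,5-tetramethyl-1,3,2-dioxaborolan-2-yl)indole | Cc1ccc(cc1)S(=O)(=O)n1cc(B2OC(C)(C)C(C)(C)O2)c2ccccc12
F2 | step 3 | 3,4-bis(1-tosylindol-3-yl)-1-(triisopropylsilyl)pyrrole | CC(C)[Si](C(C)C)(C(C)C)n1cc(-c2cn(S(=O)(=O)c3ccc(C)cc3)c3ccccc23)c(-c2cn(S(=O)(=O)c3ccc(C)cc3)c3ccccc23)c1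
F3 | step 3 | 3,4-bis(1-tosylindol-3-yl)-1H-pyrrole | c1[nH]cc(-c2cn(S(=O)(=O)c3ccc(C)cc3)c3ccccc23)c1-c1cn(S(=O)(=O)c2ccc(C)cc2)c2ccccc12
F4 | step 3 | 2,2,2-trichloro-1-[3,4-bis(1-tosylindol-3-yl)-1H-pyrrol-2-yl]ethanone | O=C(c1[nH]cc(-c2cn(S(=O)(=O)c3ccc(C)cc3)c3ccccc23)c1-c1cn(S(=O)(=O)c2ccc(C)cc2)c2ccccc12)C(Cl)(Cl)Cl
F5 | step 1 | (1-tosylindol-3-yl)methanol | Cc1ccc(cc1)S(=O)(=O)n1cc(CO)c2ccccc12
F6 | step 1 | 3-(bromomethyl)-1-tosylindole | Cc1ccc(cc1)S(=O)(=O)n1cc(CBr)c2ccccc12
F7 | step 4 | methyl 5-iodo-3,4-bis(1-tosylindol-3-yl)-1H-pyrrole-2-carboxylate | COC(=O)c1[nH]c(I)c(-c2cn(S(=O)(=O)c3ccc(C)cc3)c3ccccc23)c1-c1cn(S(=O)(=O)c2ccc(C)cc2)c2ccccc12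
F8 | step 4 | methyl 5-(1-ethoxyvinyl)-3,4-bis(1-tosylindol-3-yl)-1H-pyrrole-2-carboxylate | CCOC(=C)c1[nH]c(C(=O)OC)c(-c2cn(S(=O)(=O)c3ccc(C)cc3)c3ccccc23)c1-c1cn(S(=O)(=O)c2ccc(C)cc2)c2ccccc12
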